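**Plan**

- Target 20 is 6-hydroxykaempferol 7-O-sulfate. Flavonol numbering (O1, C2–C4, C4a, C5–C8, C8a; ring A benzo, ring C pyranone, ring B aryl) is used for every intermediate.
- Retrosynthesis: cut O7–S and the O-benzyl and O-benzyloxycarbonyl groups; cut ring A at C6–C7 and C8–C8a, which leads back to a 4-pyranone with a diazoacetyl group on C8a and a (Z)-enediol unit on C4a; then cut C4a–C5, C2–C1′ and the ester, back to comenic acid.
- Enabling feature: O7 stands on C7 between oxygenated C6 and unsubstituted C8 of ring A. A ketene at C7, linked through C8 to C8a, together with the C8a=C4a bond of ring C and a C5=C6 enediol bond on C4a, is a dienylketene that closes to a phenol whose single free hydroxyl is O7.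
- Forward: ring C is bought as comenic acid (its carboxyl carbon becomes C7). Ring B is joined by Suzuki coupling, C5–C6 by zincation/acylation and enol carbonate formation, and diazomethane supplies C8. Ring A closes last, followed by sulfation of O7 and one hydrogenolysis.
- Stereochemistry: the target has no stereocentre. The only stereo-element on the way is the (Z) enediol double bond, set by the enolate geometry in step 6 and erased on aromatisation.

Key step: step 9

Assumption: the sulfate monoesters 19 and 20 are named and drawn as free hydrogen sulfates, as the target is drawn; in practice 19 would be carried as its sodium salt and 20 protonated on a sulfonic acid resin in the last work-up. Diazomethane is used as a separately prepared ethereal solution.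

**Route**

Step 1
Reactants: 1 comenic acid (5-hydroxy-4-oxo-4H-pyran-2-carboxylic acid)
Product: 2 6-bromo-5-hydroxy-4-oxo-4H-pyran-2-carboxylic acid
Conditions: Br2, H2O, 0 → 25 °C
Reagents that add atoms: bromine, BrBr
Why: Electrophilic bromination of the enolised 3-hydroxy-4-pyranone should occur only at pyranone C6 (the future C2), the one free carbon ortho to the hydroxyl, as is usual for kojic-acid-type substrates.

Step 2
Reactants: 2 6-bromo-5-hydroxy-4-oxo-4H-pyran-2-carboxylic acid
Product: 3 tert-butyl 6-bromo-5-hydroxy-4-oxo-4H-pyran-2-carboxylate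
Conditions: t-BuOC(=NH)CCl3, THF, 25 °C
Reagents that add atoms: tert-butyl 2,2,2-trichloroacetimidate, CC(C)(C)OC(=N)C(Cl)(Cl)Cl
Why: Imidate esterification (acid-triggered tert-butyl transfer) should convert the strongly acidic carboxyl group selectively, and the tert-butyl ester is chosen because it withstands the later base, organozinc and enolate steps without acting as an acylating agent.

Step 3
Reactants: 3 tert-butyl 6-bromo-5-hydroxy-4-oxo-4H-pyran-2-carboxylate
Product: 4 tert-butyl 5-(benzyloxy)-6-bromo-4-oxo-4H-pyran-2-carboxylate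
Conditions: BnBr, K2CO3, DMF, 25 °C
Reagents that add atoms: benzyl bromide, BrCc1ccccc1
Why: Williamson etherification of the acidic enolic hydroxyl with a mild carbonate base should be clean and protects the future O3 in a form that hydrogenolysis removes at the end.

Step 4
Reactants: 4 tert-butyl 5-(benzyloxy)-6-bromo-4-oxo-4H-pyran-2-carboxylate; 5 [4-(benzyloxy)phenyl]boronic acid
Product: 6 tert-butyl 5-(benzyloxy)-6-[4-(benzyloxy)phenyl]-4-oxo-4H-pyran-2-carboxylate
Conditions: Pd(PPh3)4 (cat.), K2CO3, 1,4-dioxane/H2O, 80 °C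
Reagents that add atoms: none
Why: Suzuki–Miyaura coupling should proceed readily because the bromide is a vinylogous acyl bromide that adds quickly to zerovalent palladium, which joins ring B to the future C2.

Step 5
Reactants: 6 tert-butyl 5-(benzyloxy)-6-[4-(benzyloxy)phenyl]-4-oxo-4H-pyran-2-carboxylate; 7 2-(benzyloxy)acetyl chloride
Product: 9 tert-butyl 5-(benzyloxy)-3-[2-(benzyloxy)acetyl]-6-[4-(benzyloxy)phenyl]-4-oxo-4H-pyran-2-carboxylate, via pyranon-3-ylzinc chloride 8 (not isolated)
Conditions: TMPZnCl·LiCl, THF, 25 °C; then 7 (excess), Pd(PPh3)4 (cat.), 25 °C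
Reagents that add atoms: none
Why: Directed deprotonative zincation with the hindered zinc amide should take place at the only ring C–H, flanked by the ketone and the ester, and the arylzinc chloride is then acylated under palladium catalysis (Negishi acylation), which places C5 and C6 on the future C4a with tolerance of all esters and ethers.

Step 6
Reactants: 9 tert-butyl 5-(benzyloxy)-3-[2-(benzyloxy)acetyl]-6-[4-(benzyloxy)phenyl]-4-oxo-4H-pyran-2-carboxylate
Product: 11 tert-butyl 5-(benzyloxy)-3-[(Z)-2-(benzyloxy)-1-{[(benzyloxy)carbonyl]oxy}ethenyl]-6-[4-(benzyloxy)phenyl]-4-oxo-4H-pyran-2-carboxylate, via sodium (Z)-enolate 10 (not isolated)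
Conditions: NaN(SiMe3)2, THF, −78 °C; then ClCO2Bn, −78 → −40 °C
Reagents that add atoms: benzyl chloroformate, O=C(Cl)OCc1ccccc1
Why: Deprotonation at the only enolisable position should give the (Z)-enolate (benzyloxy group cis to the oxide for steric and chelation reasons), which the chloroformate acylates on oxygen (enolate O-acylation) while the tert-butyl ester resists Claisen-type and lactone-forming cyclisation; the benzyl carbonate on the future O5 later falls to the same hydrogenolysis as the ethers.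

Step 7
Reactants: 11 tert-butyl 5-(benzyloxy)-3-[(Z)-2-(benzyloxy)-1-{[(benzyloxy)carbonyl]oxy}ethenyl]-6-[4-(benzyloxy)phenyl]-4-oxo-4H-pyran-2-carboxylate
Product: 13 5-(benzyloxy)-3-[(Z)-2-(benzyloxy)-1-{[(benzyloxy)carbonyl]oxy}ethenyl]-6-[4-(benzyloxy)phenyl]-4-oxo-4H-pyran-2-carboxylic acid, via trimethylsilyl ester 12 (not isolated)
Conditions: Me3SiOTf, 2,6-lutidine, CH2Cl2, 0 °C; then aq. KH2PO4
Reagents that add atoms: none
Why: Silyl-triflate-mediated cleavage of the tert-butyl ester (silylation of the carbonyl oxygen, loss of 2-methylpropene, hydrolysis of the silyl ester on work-up) should free the carboxyl group under buffered, non-protic conditions that leave the benzyl carbonate, the benzyl ethers and the enediol double bond untouched.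

Step 8
Reactants: 13 5-(benzyloxy)-3-[(Z)-2-(benzyloxy)-1-{[(benzyloxy)carbonyl]oxy}ethenyl]-6-[4-(benzyloxy)phenyl]-4-oxo-4H-pyran-2-carboxylic acid
Product: 15 benzyl (Z)-2-(benzyloxy)-1-{5-(benzyloxy)-6-[4-(benzyloxy)phenyl]-2-(diazoacetyl)-4-oxo-4H-pyran-3-yl}ethenyl carbonate, via mixed carbonic anhydride 14 (not isolated)
Conditions: i-BuOCOCl, N-methylmorpholine, THF, −15 °C; then CH2N2, Et2O, 0 °C
Reagents that add atoms: diazomethane, C=[N+]=[N-]
Why: Acylation of diazomethane by a mixed carbonic anhydride, the first half of an Arndt–Eistert sequence, should give the diazoketone under base-buffered conditions in which the carboxylic acid cannot add to the neighbouring enediol double bond, and it brings in the future C8.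

Step 9
Reactants: 15 benzyl (Z)-2-(benzyloxy)-1-{5-(benzyloxy)-6-[4-(benzyloxy)phenyl]-2-(diazoacetyl)-4-oxo-4H-pyran-3-yl}ethenyl carbonate
Product: 18 benzyl 3,6-bis(benzyloxy)-2-[4-(benzyloxy)phenyl]-7-hydroxy-4-oxo-4H-chromen-5-yl carbonate, via dienylketene 16 (not isolated), via cyclohexadienone 17 (not isolated)
Conditions: hν (440 nm LEDs), dry PhMe (0.005 M), 25 °C; then 60 °C
Reagents that add atoms: none
Why: Blue-light excitation of the diazoketone should expel N2 with a concerted 1,2-shift of the pyranone carbon C8a from the acyl carbon to the diazo carbon (photochemical Wolff rearrangement, forming C8–C8a), which leaves the former carboxyl carbon as the ketene carbon C7. The ketene C7=C8, the C8a=C4a bond of ring C and the C5=C6 enediol bond form a dienylketene held cisoid by the ring, and it closes the six-membered ring A by a thermal disrotatory six-electron electrocyclisation between C7 and C6; this is the ring-forming event of the known aromatic annulations through dienylketenes and of the conversion of ortho-alkenylaryl diazoketones into fused phenols, here applied to a 4-pyranone. The cyclohexa-2,4-dienone 17 carries H and OBn on the sp3 carbon C6 and should enolise at once to the phenol, so no stereocentre survives and O7, the former acyl oxygen, is the only free hydroxyl. Periselectivity for six-electron closure over ketene dimerisation, (2+2) addition or capture by the product phenol is secured by the cis placement of both arms on C8a=C4a, by the (Z) geometry that turns the small hydrogen of C6 inward, by the weak aromaticity of the pyranone and by high dilution in a dry, non-nucleophilic solvent. Visible light without a metal keeps carbene-type addition to the enediol bond in check and leaves the 3-benzyloxyflavone chromophore of the product, which is photolabile in the ultraviolet, unexcited.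

Step 10
Reactants: 18 benzyl 3,6-bis(benzyloxy)-2-[4-(benzyloxy)phenyl]-7-hydroxy-4-oxo-4H-chromen-5-yl carbonate
Product: 19 3,6-bis(benzyloxy)-5-{[(benzyloxy)carbonyl]oxy}-2-[4-(benzyloxy)phenyl]-4-oxo-4H-chromen-7-yl hydrogen sulfate
Conditions: SO3·pyridine, pyridine, 40 °C
Reagents that add atoms: sulfur trioxide–pyridine complex, O=S(=O)([O-])[n+]1ccccc1
Why: O-Sulfonation with the sulfur trioxide–amine complex should esterify O7 alone because it is the only free hydroxyl, the benzyl ethers and the benzyl carbonate being inert to the reagent.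

Step 11
Reactants: 19 3,6-bis(benzyloxy)-5-{[(benzyloxy)carbonyl]oxy}-2-[4-(benzyloxy)phenyl]-4-oxo-4H-chromen-7-yl hydrogen sulfate
Product: 20 3,5,6-trihydroxy-2-(4-hydroxyphenyl)-4-oxo-4H-chromen-7-yl hydrogen sulfate
Conditions: H2 (1 atm), Pd/C, MeOH/THF, 25 °C
Reagents that add atoms: none
Why: Catalytic hydrogenolysis should cleave the three benzyl ethers and the benzyl carbonate (which then loses CO2) in one operation, whereas aryl sulfate monoesters and the flavonol double bond survive these neutral conditions.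

**Compound list**

1 | comenic acid (5-hydroxy-4-oxo-4H-pyran-2-carboxylic acid) | OC(=O)c1cc(=O)c(O)co1 | starting material
2 | 6-bromo-5-hydroxy-4-oxo-4H-pyran-2-carboxylic acid | OC(=O)c1cc(=O)c(O)c(Br)o1 | intermediate
3 | tert-butyl 6-bromo-5-hydroxy-4-oxo-4H-pyran-2-carboxylate | CC(C)(C)OC(=O)c1cc(=O)c(O)c(Br)o1 | intermediate
4 | tert-butyl 5-(benzyloxy)-6-bromo-4-oxo-4H-pyran-2-carboxylate | CC(C)(C)OC(=O)c1cc(=O)c(OCc2ccccc2)c(Br)o1 | intermediate
5 | [4-(benzyloxy)phenyl]boronic acid | OB(O)c1ccc(OCc2ccccc2)cc1 | starting material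
6 | tert-butyl 5-(benzyloxy)-6-[4-(benzyloxy)phenyl]-4-oxo-4H-pyran-2-carboxylate | CC(C)(C)OC(=O)c1cc(=O)c(OCc2ccccc2)c(-c2ccc(OCc3ccccc3)cc2)o1 | intermediate
7 | 2-(benzyloxy)acetyl chloride | O=C(Cl)COCc1ccccc1 | starting material
8 | {5-(benzyloxy)-6-[4-(benzyloxy)phenyl]-2-(tert-butoxycarbonyl)-4-oxo-4H-pyran-3-yl}zinc chloride (LiCl complex) | CC(C)(C)OC(=O)c1c([Zn]Cl)c(=O)c(OCc2ccccc2)c(-c2ccc(OCc3ccccc3)cc2)o1 | intermediate
9 | tert-butyl 5-(benzyloxy)-3-[2-(benzyloxy)acetyl]-6-[4-(benzyloxy)phenyl]-4-oxo-4H-pyran-2-carboxylate | CC(C)(C)OC(=O)c1c(C(=O)COCc2ccccc2)c(=O)c(OCc2ccccc2)c(-c2ccc(OCc3ccccc3)cc2)o1 | intermediate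
10 | sodium (Z)-2-(benzyloxy)-1-{5-(benzyloxy)-6-[4-(benzyloxy)phenyl]-2-(tert-butoxycarbonyl)-4-oxo-4H-pyran-3-yl}ethen-1-olate | CC(C)(C)OC(=O)c1c(/C([O-])=C/OCc2ccccc2)c(=O)c(OCc2ccccc2)c(-c2ccc(OCc3ccccc3)cc2)o1.[Na+] | intermediate
11 | tert-butyl 5-(benzyloxy)-3-[(Z)-2-(benzyloxy)-1-{[(benzyloxy)carbonyl]oxy}ethenyl]-6-[4-(benzyloxy)phenyl]-4-oxo-4H-pyran-2-carboxylate | CC(C)(C)OC(=O)c1c(/C(OC(=O)OCc2ccccc2)=C/OCc2ccccc2)c(=O)c(OCc2ccccc2)c(-c2ccc(OCc3ccccc3)cc2)o1 | intermediate
12 | trimethylsilyl 5-(benzyloxy)-3-[(Z)-2-(benzyloxy)-1-{[(benzyloxy)carbonyl]oxy}ethenyl]-6-[4-(benzyloxy)phenyl]-4-oxo-4H-pyran-2-carboxylate | C[Si](C)(C)OC(=O)c1c(/C(OC(=O)OCc2ccccc2)=C/OCc2ccccc2)c(=O)c(OCc2ccccc2)c(-c2ccc(OCc3ccccc3)cc2)o1 | intermediate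
13 | 5-(benzyloxy)-3-[(Z)-2-(benzyloxy)-1-{[(benzyloxy)carbonyl]oxy}ethenyl]-6-[4-(benzyloxy)phenyl]-4-oxo-4H-pyran-2-carboxylic acid | OC(=O)c1c(/C(OC(=O)OCc2ccccc2)=C/OCc2ccccc2)c(=O)c(OCc2ccccc2)c(-c2ccc(OCc3ccccc3)cc2)o1 | intermediate
14 | 5-(benzyloxy)-3-[(Z)-2-(benzyloxy)-1-{[(benzyloxy)carbonyl]oxy}ethenyl]-6-[4-(benzyloxy)phenyl]-4-oxo-4H-pyran-2-carboxylic 2-methylpropyl carbonic anhydride | CC(C)COC(=O)OC(=O)c1c(/C(OC(=O)OCc2ccccc2)=C/OCc2ccccc2)c(=O)c(OCc2ccccc2)c(-c2ccc(OCc3ccccc3)cc2)o1 | intermediate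
15 | benzyl (Z)-2-(benzyloxy)-1-{5-(benzyloxy)-6-[4-(benzyloxy)phenyl]-2-(diazoacetyl)-4-oxo-4H-pyran-3-yl}ethenyl carbonate | [N-]=[N+]=CC(=O)c1c(/C(OC(=O)OCc2ccccc2)=C/OCc2ccccc2)c(=O)c(OCc2ccccc2)c(-c2ccc(OCc3ccccc3)cc2)o1 | intermediate
16 | benzyl (Z)-2-(benzyloxy)-1-{5-(benzyloxy)-6-[4-(benzyloxy)phenyl]-4-oxo-2-(2-oxoethenyl)-4H-pyran-3-yl}ethenyl carbonate | O=C=Cc1c(/C(OC(=O)OCc2ccccc2)=C/OCc2ccccc2)c(=O)c(OCc2ccccc2)c(-c2ccc(OCc3ccccc3)cc2)o1 | intermediate
17 | benzyl 3,6-bis(benzyloxy)-2-[4-(benzyloxy)phenyl]-4,7-dioxo-6,7-dihydro-4H-chromen-5-yl carbonate (racemic at C6) | O=C1C=C2OC(-c3ccc(OCc4ccccc4)cc3)=C(OCc3ccccc3)C(=O)C2=C(OC(=O)OCc2ccccc2)C1OCc1ccccc1 | intermediate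
18 | benzyl 3,6-bis(benzyloxy)-2-[4-(benzyloxy)phenyl]-7-hydroxy-4-oxo-4H-chromen-5-yl carbonate | O=c1c(OCc2ccccc2)c(-c2ccc(OCc3ccccc3)cc2)oc2cc(O)c(OCc3ccccc3)c(OC(=O)OCc3ccccc3)c12 | intermediate
19 | 3,6-bis(benzyloxy)-5-{[(benzyloxy)carbonyl]oxy}-2-[4-(benzyloxy)phenyl]-4-oxo-4H-chromen-7-yl hydrogen sulfate | O=c1c(OCc2ccccc2)c(-c2ccc(OCc3ccccc3)cc2)oc2cc(OS(=O)(=O)O)c(OCc3ccccc3)c(OC(=O)OCc3ccccc3)c12 | intermediate
20 | 3,5,6-trihydroxy-2-(4-hydroxyphenyl)-4-oxo-4H-chromen-7-yl hydrogen sulfate | O=c1c(O)c(-c2ccc(O)cc2)oc2cc(OS(=O)(=O)O)c(O)c(O)c12 | target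

**Count and risks**

Total steps: 11. Longest linear sequence: 11 steps (1 to 20).

Steps most likely to fail, in order: step 9, step 6, step 5.

Step 9. The photogenerated ketene may be consumed by the product phenol or by traces of water before it closes, carbene-type addition to the neighbouring enediol bond may compete, or closure may be slow because the central double bond belongs to the pyranone. Ring A would then be closed by ionic chemistry instead. Setting out from 15, silver-catalysed Wolff rearrangement in methanol (PhCO2Ag, Et3N, MeOH, 25 °C, dark; Arndt–Eistert homologation, the ketene 16 now being intercepted on purpose by the solvent) would give methyl {5-(benzyloxy)-3-[(Z)-2-(benzyloxy)-1-{[(benzyloxy)carbonyl]oxy}ethenyl]-6-[4-(benzyloxy)phenyl]-4-oxo-4H-pyran-2-yl}acetate F1. NaOMe in MeOH/THF would remove the enol carbonate to give the keto ester methyl {5-(benzyloxy)-3-[2-(benzyloxy)acetyl]-6-[4-(benzyloxy)phenyl]-4-oxo-4H-pyran-2-yl}acetate F2, whose C6 enolate should attack the ester carbon C7 (Dieckmann-type Claisen condensation) and aromatise to 3,6-bis(benzyloxy)-2-[4-(benzyloxy)phenyl]-5,7-dihydroxy-4H-chromen-4-one F3. SO3·pyridine should sulfate only O7, the 5-hydroxyl being held in a hydrogen bond to the C4 carbonyl, to give 3,6-bis(benzyloxy)-2-[4-(benzyloxy)phenyl]-5-hydroxy-4-oxo-4H-chromen-7-yl hydrogen sulfate F4. Hydrogenolysis as in step 11 then comes back to the route at 20.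

Step 6. The free enolate may be acylated on carbon instead of oxygen, or may be lost by attack on the electrophilic pyranone and ester before it is trapped. The enol carbonate would then be made without a free amide-generated enolate. Setting out from 9, soft enolisation (Me3SiOTf, Et3N, CH2Cl2, 0 °C) would give tert-butyl 5-(benzyloxy)-3-{(Z)-2-(benzyloxy)-1-[(trimethylsilyl)oxy]ethenyl}-6-[4-(benzyloxy)phenyl]-4-oxo-4H-pyran-2-carboxylate F5. Slow addition of [Bu4N][Ph3SiF2] to F5 and ClCO2Bn in THF at −78 °C should release the enolate only in the presence of the chloroformate (fluoride-triggered desilylative O-acylation), and the sequence comes back to the route at 11.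

Step 5. The acid chloride may be lost by dehydrochlorination to benzyloxyketene under the action of the liberated amine, and acyl transfer to the doubly flanked carbon–zinc bond may be sluggish. The C4a–C5 bond would then be made by carbonyl addition. Setting out from 6 by way of its zinc derivative 8, iodolysis (I2, THF) would give tert-butyl 5-(benzyloxy)-6-[4-(benzyloxy)phenyl]-3-iodo-4-oxo-4H-pyran-2-carboxylate F6. Iodine–magnesium exchange (iPrMgCl·LiCl, THF, −78 °C) would give {5-(benzyloxy)-6-[4-(benzyloxy)phenyl]-2-(tert-butoxycarbonyl)-4-oxo-4H-pyran-3-yl}magnesium chloride F7. Addition to commercial 2-(benzyloxy)acetaldehyde with a cold acidic quench would give racemic tert-butyl 5-(benzyloxy)-3-[2-(benzyloxy)-1-hydroxyethyl]-6-[4-(benzyloxy)phenyl]-4-oxo-4H-pyran-2-carboxylate F8. Oxidation with Dess–Martin periodinane then comes back to the route at 9.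

**Further compounds**

F1 | step 9 | methyl {5-(benzyloxy)-3-[(Z)-2-(benzyloxy)-1-{[(benzyloxy)carbonyl]oxy}ethenyl]-6-[4-(benzyloxy)phenyl]-4-oxo-4H-pyran-2-yl}acetate | COC(=O)Cc1c(/C(OC(=O)OCc2ccccc2)=C/OCc2ccccc2)c(=O)c(OCc2ccccc2)c(-c2ccc(OCc3ccccc3)cc2)o1
F2 | step 9 | methyl {5-(benzyloxy)-3-[2-(benzyloxy)acetyl]-6-[4-(benzyloxy)phenyl]-4-oxo-4H-pyran-2-yl}acetate | COC(=O)Cc1c(C(=O)COCc2ccccc2)c(=O)c(OCc2ccccc2)c(-c2ccc(OCc3ccccc3)cc2)o1
F3 | step 9 | 3,6-bis(benzyloxy)-2-[4-(benzyloxy)phenyl]-5,7-dihydroxy-4H-chromen-4-one | O=c1c(OCc2ccccc2)c(-c2ccc(OCc3ccccc3)cc2)oc2cc(O)c(OCc3ccccc3)c(O)c12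
F4 | step 9 | 3,6-bis(benzyloxy)-2-[4-(benzyloxy)phenyl]-5-hydroxy-4-oxo-4H-chromen-7-yl hydrogen sulfate | O=c1c(OCc2ccccc2)c(-c2ccc(OCc3ccccc3)cc2)oc2cc(OS(=O)(=O)O)c(OCc3ccccc3)c(O)c12
F5 | step 6 | tert-butyl 5-(benzyloxy)-3-{(Z)-2-(benzyloxy)-1-[(trimethylsilyl)oxy]ethenyl}-6-[4-(benzyloxy)phenyl]-4-oxo-4H-pyran-2-carboxylate | CC(C)(C)OC(=O)c1c(/C(O[Si](C)(C)C)=C/OCc2ccccc2)c(=O)c(OCc2ccccc2)c(-c2ccc(OCc3ccccc3)cc2)o1
F6 | step 5 | tert-butyl 5-(benzyloxy)-6-[4-(benzyloxy)phenyl]-3-iodo-4-oxo-4H-pyran-2-carboxylate | CC(C)(C)OC(=O)c1c(I)c(=O)c(OCc2ccccc2)c(-c2ccc(OCc3ccccc3)cc2)o1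
F7 | step 5 | {5-(benzyloxy)-6-[4-(benzyloxy)phenyl]-2-(tert-butoxycarbonyl)-4-oxo-4H-pyran-3-yl}magnesium chloride | CC(C)(C)OC(=O)c1c([Mg]Cl)c(=O)c(OCc2ccccc2)c(-c2ccc(OCc3ccccc3)cc2)o1
F8 | step 5 | tert-butyl 5-(benzyloxy)-3-[2-(benzyloxy)-1-hydroxyethyl]-6-[4-(benzyloxy)phenyl]-4-oxo-4H-pyran-2-carboxylate (racemic) | CC(C)(C)OC(=O)c1c(C(O)COCc2ccccc2)c(=O)c(OCc2ccccc2)c(-c2ccc(OCc3ccccc3)cc2)o1
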